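**Plan**

- Retrosynthesis cuts, in order: the C5 O–benzyl bond; the C4–C4' bond between chroman C4 and naphthalene C4' (para to the C1' methoxy group), made with C4 at the ketone oxidation level; the C4 carbonyl back to an exocyclic C4=CH2; C4–C4a (Heck closure); O1–C2 (Mitsunobu etherification).
- Enabling feature: chroman C4 is benzylic to C4a, which lies between the two oxygen-bearing ring carbons C5 and C8a (O1). Once C4 also carries the 4-methoxynaphthyl group, a C4 carbinol ionizes in mild acid to a well-stabilized cation. Naphthalene C4' is the nucleophilic site para to OMe.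
- Forward order: both benzenoid systems are bought. The pyran ring is built on 2-bromoresorcinol by ether formation (O1–C2), then 6-exo Heck cyclization (C4–C4a). Ozonolysis gives the chromanone; the bromonaphthalene is joined as its ArCeCl2 reagent and the carbinol is reduced in the same step; hydrogenolysis ends the route.
- Stereochemistry: C2 (S) comes from (R)-pent-4-en-2-ol with Mitsunobu inversion. C4 (S) is set by substrate control from C2: hydride is the last group to enter C4 and adds trans to the methyl group, which puts the naphthyl group cis to it. An arene-last alkylation of a C4 cation would be expected to give the trans isomer instead.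

Key step: step 6

**Route**

Step 1
Reactants: 1 1,8-dimethoxynaphthalene
Product: 2 1-bromo-4,5-dimethoxynaphthalene (4-bromo-1,8-dimethoxynaphthalene)
Conditions: NBS (1.0 equiv), MeCN, 0 °C to rt
Reagents that add atoms: N-bromosuccinimide, O=C1CCC(=O)N1Br
Why: Electrophilic aromatic bromination of the electron-rich naphthalene should occur at C4, para to a methoxy group and the most nucleophilic unhindered position, and one equivalent of NBS at low temperature should hold it at the monobromide.

Step 2
Reactants: 3 2-bromobenzene-1,3-diol (2-bromoresorcinol)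
Product: 4 3-(benzyloxy)-2-bromophenol
Conditions: BnBr (1.0 equiv), K2CO3 (1.1 equiv), acetone, reflux; recovered 3 recycled
Reagents that add atoms: benzyl bromide, BrCc1ccccc1
Why: Williamson O-alkylation of one of the two equivalent hydroxyl groups with a limiting amount of benzyl bromide should give the mono-ether, which is separable from recovered diol and bis-ether.

Step 3
Reactants: 4 3-(benzyloxy)-2-bromophenol; 5 (R)-pent-4-en-2-ol
Product: 6 1-(benzyloxy)-2-bromo-3-{[(2S)-pent-4-en-2-yl]oxy}benzene
Conditions: PPh3, diisopropyl azodicarboxylate, THF, 0 °C to rt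
Reagents that add atoms: none
Why: In the Mitsunobu reaction the phenoxide displaces the alkoxyphosphonium group of 5 by SN2, so the R carbinol centre is inverted to the S aryl ether that becomes C2, and a homoallylic secondary alcohol offers no easy elimination path.

Step 4
Reactants: 6 1-(benzyloxy)-2-bromo-3-{[(2S)-pent-4-en-2-yl]oxy}benzene
Product: 7 (2S)-5-(benzyloxy)-2-methyl-4-methylidene-3,4-dihydro-2H-chromene
Conditions: Pd(OAc)2 (5 mol %), P(o-tol)3 (12 mol %), Ag2CO3 (1.0 equiv), MeCN, 80 °C
Reagents that add atoms: none
Why: Intramolecular Mizoroki–Heck reaction: oxidative addition of the C–Br bond to zerovalent palladium, 6-exo-trig carbopalladation of the terminal alkene (forming C4–C4a) and syn β-hydride elimination of the only available hydrogen (C4–H) should give the exocyclic alkene, while Ag2CO3 removes bromide and suppresses the Pd–H re-addition that would move the double bond into the ring; C2 is not involved.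

Step 5
Reactants: 7 (2S)-5-(benzyloxy)-2-methyl-4-methylidene-3,4-dihydro-2H-chromene
Product: 9 (2S)-5-(benzyloxy)-2-methyl-2,3-dihydro-4H-chromen-4-one, via spiro ozonide 8 (not isolated)
Conditions: O3, CH2Cl2, −78 °C; then Me2S, −78 °C to rt
Reagents that add atoms: ozone, [O-][O+]=O
Why: Ozonolysis with reductive work-up should cleave the 1,1-disubstituted styrene-type alkene much faster than ozone attacks the arene or the benzyl ether, and it unveils the C4 ketone under neutral conditions that cannot cause retro-oxa-Michael racemization at C2.

Step 6
Reactants: 2 1-bromo-4,5-dimethoxynaphthalene; 9 (2S)-5-(benzyloxy)-2-methyl-2,3-dihydro-4H-chromen-4-one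
Product: 13 (2S,4S)-5-(benzyloxy)-4-(4,5-dimethoxynaphthalen-1-yl)-2-methyl-3,4-dihydro-2H-chromene, via aryllithium 10 (not isolated), via arylcerium dichloride 11 (not isolated), via tertiary carbinol 12 (not isolated)
Conditions: 2, n-BuLi, THF, −78 °C; CeCl3, −78 °C; 9, −78 to −40 °C; aq NH4Cl; crude 12, Et3SiH, CF3CO2H, CH2Cl2, −40 to 0 °C; aq NaHCO3
Reagents that add atoms: none
Why: Bromine–lithium exchange on 2 and transmetalation to CeCl3 give the weakly basic, oxophilic ArCeCl2 reagent 11, which adds 1,2 to the hindered, enolizable ketone 9 and so forms the C4–C4' bond; carbinol 12, whose C4 is benzylic to a ring carbon (C4a) lying between the oxygen-bearing carbons C5 and C8a and now also carries a 4-methoxynaphthyl group, ionizes in CF3CO2H to a strongly stabilized diaryl carbocation that takes hydride from Et3SiH. The closest known reaction type is the addition of an aryl organometallic to a carbonyl group followed by ionic hydrogenation of the resulting benzylic or anomeric carbinol, as practised for C-aryl glycosides. No ring is closed. The new C4 stereocentre is controlled by the C2 methyl group: in the sofa-shaped cation C2 is the out-of-plane atom with methyl pseudoequatorial, and hydride enters along the pseudoaxial line on the face toward which C2 is displaced (staggered to the C3–H bonds), which is trans to the methyl group, so the naphthyl group ends cis to methyl (2S,4S), and the minor conformer with axial methyl shields the other face and leads to the same isomer. The step needs addition instead of enolization and high facial selectivity: the first is secured by the organocerium at −78 °C (which also prevents E1cB opening of the β-aryloxy ketone and loss of the C2 configuration), the second by the C2 centre together with the design that makes hydride, not the arene, the last group to bond to C4. Benzyl and methyl ethers are inert under these conditions, any 4-aryl-2H-chromene formed by proton loss is re-protonated at C3 to the same cation, and a cold NaHCO3 quench keeps the acid-labile C4–aryl bond of 13 from ionizing again.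

Step 7
Reactants: 13 (2S,4S)-5-(benzyloxy)-4-(4,5-dimethoxynaphthalen-1-yl)-2-methyl-3,4-dihydro-2H-chromene
Product: 14 cladonaphchrom B, (2S,4S)-4-(4,5-dimethoxynaphthalen-1-yl)-2-methyl-3,4-dihydro-2H-chromen-5-ol
Conditions: H2 (1 atm), Pd/C (10 wt %), EtOAc/EtOH, rt
Reagents that add atoms: none
Why: Hydrogenolysis of the aryl benzyl ether over Pd/C under neutral conditions should free the C5 phenol without touching the methyl ethers, the naphthalene or either stereocentre, giving the target.

**Compound list**

1 | 1,8-dimethoxynaphthalene | COc1cccc2cccc(OC)c12 | starting material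
2 | 1-bromo-4,5-dimethoxynaphthalene | COc1ccc(Br)c2cccc(OC)c12 | intermediate
3 | 2-bromobenzene-1,3-diol | Oc1cccc(O)c1Br | starting material
4 | 3-(benzyloxy)-2-bromophenol | Oc1cccc(OCc2ccccc2)c1Br | intermediate
5 | (R)-pent-4-en-2-ol | C=CC[C@@H](C)O | starting material
6 | 1-(benzyloxy)-2-bromo-3-{[(2S)-pent-4-en-2-yl]oxy}benzene | C=CC[C@H](C)Oc1cccc(OCc2ccccc2)c1Br | intermediate
7 | (2S)-5-(benzyloxy)-2-methyl-4-methylidene-3,4-dihydro-2H-chromene | C=C1C[C@H](C)Oc2cccc(OCc3ccccc3)c21 | intermediate
8 | spiro ozonide (1,2,4-trioxolane at C4) of 7, mixture at the spiro carbon, not isolated | C[C@H]1CC2(OCOO2)c2c(OCc3ccccc3)cccc2O1 | intermediate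
9 | (2S)-5-(benzyloxy)-2-methyl-2,3-dihydro-4H-chromen-4-one | O=C1C[C@H](C)Oc2cccc(OCc3ccccc3)c21 | intermediate
10 | (4,5-dimethoxynaphthalen-1-yl)lithium, not isolated | COc1ccc([Li])c2cccc(OC)c12 | intermediate
11 | dichloro(4,5-dimethoxynaphthalen-1-yl)cerium, not isolated | COc1ccc([Ce](Cl)Cl)c2cccc(OC)c12 | intermediate
12 | (2S)-5-(benzyloxy)-4-(4,5-dimethoxynaphthalen-1-yl)-2-methyl-3,4-dihydro-2H-chromen-4-ol, both C4 epimers, not isolated | COc1cccc2c(C3(O)C[C@H](C)Oc4cccc(OCc5ccccc5)c43)ccc(OC)c12 | intermediate
13 | (2S,4S)-5-(benzyloxy)-4-(4,5-dimethoxynaphthalen-1-yl)-2-methyl-3,4-dihydro-2H-chromene | COc1cccc2c([C@@H]3C[C@H](C)Oc4cccc(OCc5ccccc5)c43)ccc(OC)c12 | intermediate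
14 | cladonaphchrom B, (2S,4S)-4-(4,5-dimethoxynaphthalen-1-yl)-2-methyl-3,4-dihydro-2H-chromen-5-ol | COc1cccc2c([C@@H]3C[C@H](C)Oc4cccc(O)c43)ccc(OC)c12 | target

**Step count**

Total step count: 7. Longest linear sequence: 6 steps (steps 2 to 7, from 3 to 14).

**Steps most likely to fail**

Step 6. Enolization of the electronically deactivated, hindered ketone may outrun 1,2-addition, or hydride transfer to the cation may show poor facial selectivity. The fallback sets out from 9 and 2 and comes back at 14. It joins the fragments by cross-coupling at an sp2 C4 and sets C4 by surface hydrogenation. Ketone 9 would be deprotonated with KN(SiMe3)2 and trapped with PhNTf2 (THF, −78 °C) to give (2S)-5-(benzyloxy)-2-methyl-2H-chromen-4-yl trifluoromethanesulfonate F1. Bromide 2 would be borylated (B2pin2, Pd(dppf)Cl2, KOAc, dioxane, 90 °C) to 2-(4,5-dimethoxynaphthalen-1-yl)-4,4,5,5-tetramethyl-1,3,2-dioxaborolane F2. Suzuki–Miyaura coupling of the two (Pd(OAc)2, SPhos, K3PO4, toluene/H2O, 60 °C, light excluded) should give (2S)-5-(benzyloxy)-4-(4,5-dimethoxynaphthalen-1-yl)-2-methyl-2H-chromene F3. Hydrogenation of F3 over Pd/C should add H2 to the alkene face remote from the C2 methyl group and cleave the benzyl ether in the same operation, giving 14.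

Step 4. The exocyclic double bond may migrate into the ring through Pd–H re-addition, or oxidative addition may be sluggish at the aryl bromide flanked by two alkoxy groups. The fallback sets out from 6 and comes back at 9. It closes the ring by an anionic acylation instead of a palladium-catalysed carbopalladation. Ozonolysis of the terminal alkene of 6 (O3, CH2Cl2, −78 °C; Me2S) would give (3S)-3-[3-(benzyloxy)-2-bromophenoxy]butanal F4. Pinnick oxidation (NaClO2, NaH2PO4, 2-methylbut-2-ene, t-BuOH/H2O) would give (3S)-3-[3-(benzyloxy)-2-bromophenoxy]butanoic acid F5. Parham cyclization (n-BuLi, 2.2 equiv, THF, −78 °C; bromine–lithium exchange, then attack of the aryllithium on the lithium carboxylate) should deliver 9.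

Step 2. Over-alkylation may drain material, because the mono-ether phenoxide competes with the diol for benzyl bromide. The fallback sets out from 3 and comes back at 6. It differentiates the two hydroxyl groups in the Mitsunobu step, where the cheap diol can be used in excess. Alcohol 5 would be coupled with a threefold excess of 3 (PPh3, diisopropyl azodicarboxylate, THF) to give 2-bromo-3-{[(2S)-pent-4-en-2-yl]oxy}phenol F6, with the surplus diol recovered. Exhaustive benzylation of the remaining hydroxyl (BnBr, K2CO3, DMF) should then give 6, bypassing 4.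

Further compounds
F1 | step 6 | (2S)-5-(benzyloxy)-2-methyl-2H-chromen-4-yl trifluoromethanesulfonate | C[C@H]1C=C(OS(=O)(=O)C(F)(F)F)c2c(OCc3ccccc3)cccc2O1
F2 | step 6 | 2-(4,5-dimethoxynaphthalen-1-yl)-4,4,5,5-tetramethyl-1,3,2-dioxaborolane | COc1ccc(B2OC(C)(C)C(C)(C)O2)c2cccc(OC)c12
F3 | step 6 | (2S)-5-(benzyloxy)-4-(4,5-dimethoxynaphthalen-1-yl)-2-methyl-2H-chromene | COc1cccc2c(C3=C[C@H](C)Oc4cccc(OCc5ccccc5)c43)ccc(OC)c12
F4 | step 4 | (3S)-3-[3-(benzyloxy)-2-bromophenoxy]butanal | O=CC[C@H](C)Oc1cccc(OCc2ccccc2)c1Br
F5 | step 4 | (3S)-3-[3-(benzyloxy)-2-bromophenoxy]butanoic acid | OC(=O)C[C@H](C)Oc1cccc(OCc2ccccc2)c1Br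
F6 | step 2 | 2-bromo-3-{[(2S)-pent-4-en-2-yl]oxy}phenol | C=CC[C@H](C)Oc1cccc(O)c1Br
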